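**Retrosynthetic overview**
- Feature (labdane numbering): 9-H and the C20 methyl on C10 lie on the same face of ring B. The C11-C16 chain on C9 is therefore axial and cis to the C8 hydroxyl. This pattern results from a boat-type, not a chair-type, union of C9 with C10.
- End game: O3/O18 differentiation; C13-C14 by enol triflate vinylation; C11=C12 by acetonyl Wittig reaction on a C11 aldehyde; 5-H by C11-OH-directed hydrogenation of a C5=C6 alkene.
- Key disconnection: C9-C10. It is made by Ireland-Claisen rearrangement of the silyl ketene acetal of a 6-(ring A cyclohexenyl)-4-hydroxy-4-methyl delta-lactone. The C6-O bond serves as a temporary tether and is given up as ring B closes.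
- Lactone: from a ring A enal by methallylboration (C6-C7), oxidative cleavage to the C8 ketone, bromoacetylation and a SmI2 Reformatsky closure (C8-C9).
- Ring order: ring A (2-methylcyclohexane-1,3-dione, desymmetrised), then the temporary lactone ring, then ring B.

Key step: step 11

Assumption: the ketoreductase of step 2 is picked from a commercial panel by screening for the (2S,3R)-ketol; enzymes of either sense are on offer for 2,2-disubstituted cyclohexane-1,3-diones.
Convention: labdane numbering is used for all intermediates. "Lower face" is the decalin face that carries C20 (also C19, C17, 3-O, 9-H). "Upper face" is the one that carries 5-H (also C18, C11, 8-O).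

**Step 1**
Reactants: 1 2-methylcyclohexane-1,3-dione; 2 formaldehyde
Product: 3 2-(hydroxymethyl)-2-methylcyclohexane-1,3-dione
Conditions: 37% aq HCHO, Et3N (cat.), THF/H2O, 0 °C to rt
Reagents that add atoms: formaldehyde 2, C=O
Why: Aldol-type hydroxymethylation of the acidic C-2 position of a 2-alkyl-1,3-dione, a C-selective reaction that builds the still prochiral quaternary carbon C4 with C19 and C18.

**Step 2**
Reactants: 3 2-(hydroxymethyl)-2-methylcyclohexane-1,3-dione
Product: 4 (2S,3R)-3-hydroxy-2-(hydroxymethyl)-2-methylcyclohexan-1-one (3-OH cis to the C19 methyl, trans to C18)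
Conditions: ketoreductase, NADP+ (cat.), i-PrOH, phosphate buffer pH 6.5, 30 °C
Reagents that add atoms: none
Why: Enzymatic desymmetrising reduction of a prochiral 2,2-disubstituted cyclohexane-1,3-dione, in which the choice between the enantiotopic carbonyl groups fixes C4 and the hydride face fixes C3, while the slightly acidic buffer holds back retro-aldol loss of formaldehyde.

**Step 3**
Reactants: 4 (2S,3R)-ketol diol
Product: 5 (4aS,8aR)-2,2,4a-trimethylhexahydrobenzo[d][1,3]dioxin-5-one (ring A C5 ketone, trans-fused O3/O18 acetonide)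
Conditions: Me2C(OMe)2, PPTS (cat.), CH2Cl2, rt
Reagents that add atoms: 2,2-dimethoxypropane, COC(C)(C)OC
Why: Acid-catalysed transketalisation closes the six-membered acetonide of the 1,3-diol, which blocks retro-aldol cleavage and, with 3-O and C18 equatorial, holds the C19 methyl axial.

**Step 4**
Reactants: 5 ring A ketone acetonide
Product: 6 C10-methyl ketone acetonide (both C10 epimers, of no consequence)
Conditions: LiN(i-Pr)2, THF, -78 °C; MeI, -78 to 0 °C
Reagents that add atoms: iodomethane, CI
Why: Enolate alkylation at C10, the only enolisable position because C4 is quaternary, where the new centre need not be controlled since C10 becomes sp2 in the next step.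

**Step 5**
Reactants: 6 C10-methyl ketone acetonide
Product: 7 C5 enol triflate (C5=C10 tetrasubstituted alkene, C20 on C10)
Conditions: KN(SiMe3)2, THF, -78 to 0 °C; PhNTf2, 0 °C to rt
Reagents that add atoms: N-phenylbis(trifluoromethanesulfonimide), O=S(=O)(N(c1ccccc1)S(=O)(=O)C(F)(F)F)C(F)(F)F
Why: O-Triflation after deprotonation at the only available alpha position, as known for 2,2,6-trisubstituted cyclohexanones.

**Step 6**
Reactants: 7 C5 enol triflate
Product: 8 ring A enal (C6 aldehyde on C5, C5=C10 alkene)
Conditions: Pd(PPh3)4 (5 mol %), LiCl, CO (3 atm), Bu3SnH (slow addition), THF, 50 °C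
Reagents that add atoms: carbon monoxide, [C-]#[O+]
Why: Palladium-catalysed formylation of an enol triflate (oxidative addition to zerovalent palladium, CO insertion, hydride transfer from tin to the acylpalladium species), with slow hydride addition favouring insertion over direct reduction.

**Step 7**
Reactants: 8 ring A enal; 9 methallylmagnesium chloride
Product: 10 (1R)-1-(ring A cyclohexenyl)-3-methylbut-3-en-1-ol ((R)-C6 carbinol)
Conditions: (+)-Ipc2BOMe, 9, Et2O, -78 °C to rt; 8, -78 °C; 3 M NaOH, 30% H2O2, 0 °C to rt
Reagents that add atoms: methallylmagnesium chloride 9, C=C(C)C[Mg]Cl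
Why: Brown asymmetric methallylboration through a closed six-membered chair transition state, in which the reagent derived from (-)-alpha-pinene adds to the Re face of the aldehyde and sets (R)-C6 under reagent control.

**Step 8**
Reactants: 10 (R)-C6 homoallylic alcohol
Product: 12 (4R)-4-hydroxy-4-(ring A cyclohexenyl)butan-2-one (C8 ketone with C17 methyl), via triol 11 (not isolated)
Conditions: OsO4 (2 mol %), NaIO4, 2,6-lutidine, dioxane/H2O, rt
Reagents that add atoms: osmium tetroxide, O=[Os](=O)(=O)=O (delivers the oxygen); sodium periodate, [Na+].[O-]I(=O)(=O)=O (restores it)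
Why: Lemieux-Johnson oxidation, in which OsO4 takes the open 1,1-disubstituted alkene and leaves the tetrasubstituted C5=C10 alkene next to the quaternary C4, after which periodate cleaves the glycol.

**Step 9**
Reactants: 12 beta-hydroxy ketone; 13 bromoacetyl bromide
Product: 14 C6 bromoacetate of 12
Conditions: pyridine, CH2Cl2, -78 to -20 °C
Reagents that add atoms: bromoacetyl bromide 13, O=C(Br)CBr
Why: Acylation of the secondary allylic alcohol with an acid bromide under weak-base, low-temperature conditions that avoid beta-elimination of the acyloxy ketone.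

**Step 10**
Reactants: 14 C6 bromoacetate
Product: 15 (4S,6R)-4-hydroxy-4-methyl-6-(ring A cyclohexenyl)tetrahydropyran-2-one (C8 hydroxyl trans, C17 methyl cis to the cyclohexenyl group)
Conditions: SmI2 (2.5 equiv), THF, -78 °C; aq NH4Cl
Reagents that add atoms: none
Why: Samarium diiodide promoted intramolecular Reformatsky reaction of a beta-(bromoacetoxy) ketone, in which trivalent samarium binds enolate and ketone oxygens in a chair with the cyclohexenyl group equatorial and the ketone oxygen axial, so that the C8 hydroxyl ends trans to the C6 substituent.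

**Step 11**
Reactants: 15 hydroxy lactone
Product: 18 8-hydroxy-5-ene C11 carboxylic acid acetonide (C11 and 8-OH on the upper face; C20 and C17 and 9-H on the lower face), via bis-silyl ketene acetal 16 (not isolated), via silyl ester 17 (not isolated)
Conditions: Me3SiCl/Et3N (excess), THF, -78 °C, then LiN(SiMe3)2 (3.5 equiv), -78 °C to rt; toluene, 110 °C; AcOH/THF/H2O, rt
Reagents that add atoms: chlorotrimethylsilane, C[Si](C)(C)Cl (its silyl groups stand in 16 and 17 and leave again in the hydrolysis)
Why: LiN(SiMe3)2 removes the C8 hydroxyl proton and then one C9 proton, and the Me3SiCl already present caps both oxygens at -78 °C, so that neither retro-aldol cleavage nor E1cB loss of the C8 oxygen from a free enolate can set in and the cyclic O-silyl ketene acetal 16 is formed. On heating, 16 undergoes a concerted suprafacial [3,3] sigmatropic shift in which C9-C10 forms, C6-O breaks and the alkene moves from C5=C10 to C5=C6, the closest known reaction type being the Ireland-Claisen rearrangement of the silyl ketene acetals of 6-alkenyl delta-lactones and 6-alkenyl-1,4-dioxan-2-ones to cyclohexene- and dihydropyrancarboxylic acids. Ring B (C5 to C10) is closed by this pericyclic exchange of the six-membered lactone for a six-membered carbocycle, and because C9 and C6 are already tied through C8-C7 the six reacting atoms can only stack as a boat, a chair placing C7 and C8 too far apart to stay bonded. C10 is set by chirality transfer from (R)-C6, since C9 must arrive on the ring A face from which the C6 oxygen departs, which is the upper face left open by the pseudoaxial C19 methyl group. C9 is set by the ring-fixed ketene acetal geometry (C8 cis to the ring oxygen) within the boat, which lays C11 over C5, C8 over C20 and 9-H over C1, so that after relaxation C11 is axial on ring B, anti to C20 and cis to the C8 oxygen that was trans to the cyclohexenyl group in 15. The step needs face and boat selectivity, both enforced by the tether in the substrate, and it needs the shift to outrun ionisation of the allylic C6-O bond, for which acid-free conditions (Et3N, base-washed glass) and the energy gain from ketene acetal to silyl ester 17 speak; dilute AcOH then frees acid and carbinol and leaves the acetonide in place.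

**Step 12**
Reactants: 18 hydroxy acid
Product: 19 5-ene 8,11-diol acetonide
Conditions: LiAlH4, THF, 0 °C to reflux
Reagents that add atoms: none
Why: Hydride reduction of the carboxylic acid to the primary C11 carbinol, with acetonide, alkene and tertiary carbinol inert and C9 safe because the carboxylate is not enolised.

**Step 13**
Reactants: 19 5-ene 8,11-diol acetonide
Product: 20 saturated trans-decalin 8,11-diol acetonide (5-H on the upper face)
Conditions: [Ir(cod)(PCy3)(py)]PF6 (10 mol %), H2 (10-50 bar), CH2Cl2, rt
Reagents that add atoms: none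
Why: Hydroxyl-directed homogeneous hydrogenation, in which the cationic iridium catalyst binds the axial C11 hydroxyl (1,3-related to C5) and delivers H2 to C5=C6 from the upper face, which is also the face free of the C19, C20 and C17 methyl groups, giving 5-H anti to C20.

**Step 14**
Reactants: 20 saturated 8,11-diol acetonide
Product: 21 8,11-bis(triethylsilyl) ether
Conditions: Et3SiOTf (3 equiv), 2,6-lutidine, CH2Cl2, 0 °C
Reagents that add atoms: triethylsilyl trifluoromethanesulfonate, CC[Si](CC)(CC)OS(=O)(=O)C(F)(F)F
Why: Silylation with a silyl triflate and a hindered pyridine base covers the primary and the tertiary hydroxyl, the C8 ether being needed later to prevent retro-aldol cleavage of the aldehyde and hemiketal formation with the C13 ketone.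

**Step 15**
Reactants: 21 bis(triethylsilyl) ether
Product: 22 C11 aldehyde, 8-O-triethylsilyl ether (CHO axial, upper face)
Conditions: (COCl)2, DMSO, CH2Cl2, -78 to -40 °C; Et3N, -78 °C to rt
Reagents that add atoms: none
Why: Swern oxidation applied directly to the bis-silyl ether, a known selective reaction in which the chlorosulfonium salt attacks only the primary triethylsilyl ether and turns it into the aldehyde while the tertiary ether stays.

**Step 16**
Reactants: 22 C11 aldehyde; 23 1-(triphenylphosphoranylidene)propan-2-one
Product: 24 (11E)-enone (C11=C12, C13 ketone, C16 methyl)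
Conditions: toluene, 100 °C
Reagents that add atoms: 1-(triphenylphosphoranylidene)propan-2-one 23, CC(=O)C=P(c1ccccc1)(c1ccccc1)c1ccccc1
Why: Wittig olefination with a stabilised, nearly neutral ylide should give the (E)-enone without enolising the aldehyde, whose carbonyl group stands on the methyl-free upper face and whose equatorial C8-O bond is poorly aligned for E1cB loss.

**Step 17**
Reactants: 24 (11E)-enone
Product: 25 saturated C13 methyl ketone
Conditions: H2 (1 atm), Pd/C (10 wt % Pd), EtOAc, rt
Reagents that add atoms: none
Why: Heterogeneous catalytic hydrogenation of the disubstituted enone C=C bond, the only alkene present, under neutral conditions that spare ketone, silyl ether and acetonide.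

**Step 18**
Reactants: 25 C13 methyl ketone
Product: 26 terminal enol triflate (C13(OTf)=C16H2)
Conditions: LiN(i-Pr)2, THF, -78 °C; N-(5-chloropyridin-2-yl)bis(trifluoromethanesulfonimide), -78 °C
Reagents that add atoms: N-(5-chloropyridin-2-yl)bis(trifluoromethanesulfonimide), O=S(=O)(N(c1ccc(Cl)cn1)S(=O)(=O)C(F)(F)F)C(F)(F)F
Why: Kinetic deprotonation of the methyl ketone on the less substituted side (C16) and O-triflation at the same low temperature with the reactive pyridyl triflimide gives the terminal enol triflate.

**Step 19**
Reactants: 26 terminal enol triflate; 27 tributyl(vinyl)stannane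
Product: 28 13(16),14-diene, O3/O18 acetonide, 8-O-triethylsilyl ether
Conditions: Pd(PPh3)4 (5 mol %), LiCl, THF, 65 °C
Reagents that add atoms: tributyl(vinyl)stannane 27, C=C[Sn](CCCC)(CCCC)CCCC
Why: Stille cross-coupling of an enol triflate with a vinylstannane in the presence of LiCl forms C13-C14 and with it the 2-substituted buta-1,3-diene.

**Step 20**
Reactants: 28 protected diene
Product: 29 3,8,18-triol
Conditions: camphorsulfonic acid (0.2 equiv), MeOH, 0 °C to rt
Reagents that add atoms: none
Why: Acid-catalysed methanolysis removes acetonide and triethylsilyl ether together, catalytic sulfonic acid in methanol at or below room temperature being too weak to protonate the diene or ionise the tertiary carbinol.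

**Step 21**
Reactants: 29 3,8,18-triol
Product: 30 18-O-tert-butyldimethylsilyl ether
Conditions: t-BuMe2SiCl (1.1 equiv), imidazole, CH2Cl2, 0 °C
Reagents that add atoms: tert-butyldimethylsilyl chloride, CC(C)(C)[Si](C)(C)Cl
Why: Sterically controlled silylation, the primary C18 hydroxyl reacting faster than the secondary C3 and the tertiary C8 hydroxyl.

**Step 22**
Reactants: 30 18-O-silyl ether
Product: 31 3-acetate 18-O-silyl ether
Conditions: Ac2O, pyridine, DMAP (cat.), CH2Cl2, rt
Reagents that add atoms: acetic anhydride, CC(=O)OC(C)=O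
Why: DMAP-catalysed acetylation of the equatorial secondary C3 hydroxyl, the hindered tertiary C8 hydroxyl being unreactive at room temperature.

**Step 23**
Reactants: 31 3-acetate 18-O-silyl ether
Product: 32 target CNP0313672.1, (3R,4S,5S,8S,9R,10R)-3-acetoxylabda-13(16),14-diene-8,18-diol
Conditions: HF·pyridine, pyridine/THF, 0 °C to rt
Reagents that add atoms: none
Why: Fluoride-mediated desilylation in a buffered, weakly acidic medium, chosen because basic fluoride could move the acetyl group from O3 to the neighbouring primary O18.

**Compound list**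
1 | 2-methylcyclohexane-1,3-dione | CC1C(=O)CCCC1=O | starting material
2 | formaldehyde | C=O | starting material
3 | 2-(hydroxymethyl)-2-methylcyclohexane-1,3-dione | CC1(CO)C(=O)CCCC1=O | intermediate
4 | (2S,3R)-3-hydroxy-2-(hydroxymethyl)-2-methylcyclohexan-1-one | O=C1CCC[C@@H](O)[C@]1(C)CO | intermediate
5 | (4aS,8aR)-2,2,4a-trimethylhexahydrobenzo[d][1,3]dioxin-5-one | O=C1CCC[C@H]2OC(C)(C)OC[C@]12C | intermediate
6 | C10-methyl ketone acetonide (C10 epimers) | O=C1C(C)CC[C@H]2OC(C)(C)OC[C@]12C | intermediate
7 | C5 enol triflate | O=S(=O)(OC1=C(C)CC[C@H]2OC(C)(C)OC[C@]12C)C(F)(F)F | intermediate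
8 | ring A enal | O=CC1=C(C)CC[C@H]2OC(C)(C)OC[C@]12C | intermediate
9 | methallylmagnesium chloride | C=C(C)C[Mg]Cl | starting material
10 | (R)-C6 homoallylic alcohol | C=C(C)C[C@@H](O)C1=C(C)CC[C@H]2OC(C)(C)OC[C@]12C | intermediate
11 | triol from dihydroxylation (C8 epimers) | OCC(C)(O)C[C@@H](O)C1=C(C)CC[C@H]2OC(C)(C)OC[C@]12C | intermediate
12 | (R)-C6 beta-hydroxy C8 ketone | CC(=O)C[C@@H](O)C1=C(C)CC[C@H]2OC(C)(C)OC[C@]12C | intermediate
13 | bromoacetyl bromide | O=C(Br)CBr | starting material
14 | C6 bromoacetate | CC(=O)C[C@@H](OC(=O)CBr)C1=C(C)CC[C@H]2OC(C)(C)OC[C@]12C | intermediate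
15 | (4S,6R)-hydroxy lactone (key-step precursor) | O=C1C[C@@](C)(O)C[C@@H](O1)C2=C(C)CC[C@H]3OC(C)(C)OC[C@]23C | intermediate
16 | bis-silyl ketene acetal | C[Si](C)(C)OC1=C[C@@](C)(O[Si](C)(C)C)C[C@@H](O1)C2=C(C)CC[C@H]3OC(C)(C)OC[C@]23C | intermediate
17 | trimethylsilyl ester, 8-O-trimethylsilyl ether | C[Si](C)(C)OC(=O)[C@@H]1[C@]2(C)CC[C@H]3OC(C)(C)OC[C@]3(C)C2=CC[C@]1(C)O[Si](C)(C)C | intermediate
18 | 8-hydroxy-5-ene C11 acid acetonide (key-step product) | OC(=O)[C@@H]1[C@]2(C)CC[C@H]3OC(C)(C)OC[C@]3(C)C2=CC[C@]1(C)O | intermediate
19 | 5-ene 8,11-diol acetonide | OC[C@@H]1[C@]2(C)CC[C@H]3OC(C)(C)OC[C@]3(C)C2=CC[C@]1(C)O | intermediate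
20 | saturated 8,11-diol acetonide | OC[C@@H]1[C@]2(C)CC[C@H]3OC(C)(C)OC[C@]3(C)[C@H]2CC[C@]1(C)O | intermediate
21 | 8,11-bis(triethylsilyl) ether | CC[Si](CC)(CC)OC[C@@H]1[C@]2(C)CC[C@H]3OC(C)(C)OC[C@]3(C)[C@H]2CC[C@]1(C)O[Si](CC)(CC)CC | intermediate
22 | C11 aldehyde | O=C[C@@H]1[C@]2(C)CC[C@H]3OC(C)(C)OC[C@]3(C)[C@H]2CC[C@]1(C)O[Si](CC)(CC)CC | intermediate
23 | 1-(triphenylphosphoranylidene)propan-2-one | CC(=O)C=P(c1ccccc1)(c1ccccc1)c1ccccc1 | starting material
24 | (11E)-enone | CC(=O)/C=C/[C@@H]1[C@]2(C)CC[C@H]3OC(C)(C)OC[C@]3(C)[C@H]2CC[C@]1(C)O[Si](CC)(CC)CC | intermediate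
25 | C13 methyl ketone | CC(=O)CC[C@@H]1[C@]2(C)CC[C@H]3OC(C)(C)OC[C@]3(C)[C@H]2CC[C@]1(C)O[Si](CC)(CC)CC | intermediate
26 | terminal enol triflate | C=C(OS(=O)(=O)C(F)(F)F)CC[C@@H]1[C@]2(C)CC[C@H]3OC(C)(C)OC[C@]3(C)[C@H]2CC[C@]1(C)O[Si](CC)(CC)CC | intermediate
27 | tributyl(vinyl)stannane | C=C[Sn](CCCC)(CCCC)CCCC | starting material
28 | protected diene | C=CC(=C)CC[C@@H]1[C@]2(C)CC[C@H]3OC(C)(C)OC[C@]3(C)[C@H]2CC[C@]1(C)O[Si](CC)(CC)CC | intermediate
29 | 3,8,18-triol | C=CC(=C)CC[C@@H]1[C@]2(C)CC[C@@H](O)[C@](C)(CO)[C@H]2CC[C@]1(C)O | intermediate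
30 | 18-O-tert-butyldimethylsilyl ether | C=CC(=C)CC[C@@H]1[C@]2(C)CC[C@@H](O)[C@](C)(CO[Si](C)(C)C(C)(C)C)[C@H]2CC[C@]1(C)O | intermediate
31 | 3-acetate 18-O-silyl ether | C=CC(=C)CC[C@@H]1[C@]2(C)CC[C@@H](OC(C)=O)[C@](C)(CO[Si](C)(C)C(C)(C)C)[C@H]2CC[C@]1(C)O | intermediate
32 | CNP0313672.1 | C=CC(=C)CC[C@@H]1[C@]2(C)CC[C@@H](OC(C)=O)[C@](C)(CO)[C@H]2CC[C@]1(C)O | target

Total step count: 23. Longest linear sequence: 23 (steps 1 to 23).

**Steps most likely to fail**

**1. Step 11.**
- What may go wrong: the [3,3] shift may be slow. The boat forces C7 into allylic strain with C20 and brings the C17 methyl against C20. Ionisation of the allylic C6-O bond, loss of the C8 oxygen or desilylation of the ketene acetal could then take over.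
- Fallback (sets out from 10, comes back at 19): keep the methyl group and the oxygen off C8 during the rearrangement.
- Double lithiation of 10 (n-BuLi, TMEDA, Et2O; alkoxide-directed allylic metalation of the methallyl methyl group) and a CO2 quench should give the 5-hydroxy-3-methylene acid F1. EDC·HCl closes it to the 4-methylene delta-lactone F2.
- F2 holds no beta-leaving group. LiN(SiMe3)2/Me3SiCl gives the dienyl silyl ketene acetal F3, in which C8 is flat, so the C17/C20 contact is absent from the boat.
- The same shift gives the silyl ester F4 and, after hydrolysis, the 5,8(17)-dienoic acid F5. LiAlH4 gives the homoallylic alcohol F6.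
- VO(acac)2/t-BuOOH, steered by the axial C11 hydroxyl, epoxidises C8=C17 from the upper face to the spiro-epoxide F7. LiAlH4 opens it at C17 and gives 19.

**2. Step 13.**
- What may go wrong: there may be no hydrogen uptake, because the trisubstituted C5=C6 alkene lies between the quaternary C4 and C10. The catalyst may also die, or acid formed from it may start to remove the acetonide.
- Fallback (sets out from 19, comes back at 20): radical hydrogen-atom-transfer hydrogenation with Mn(dpm)3 (cat.), PhSiH3 and t-BuOOH in i-PrOH at rt.
- This places a tertiary radical on C5. The radical is quenched from the methyl-free upper face and leads to the more stable trans-decalin. The fallback makes no new compound (F0).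

**3. Step 16.**
- What may go wrong: olefination of the aldehyde between the quaternary C8 and C10 may be sluggish. Prolonged heating could then cause slow epimerisation at C9 or loss of the C8 silyloxy group.
- Fallback (sets out from 22, comes back at 28): use small, fast reagents and bring in the diene as one piece.
- Ph3P=CH2 (Ph3PCH3Br, KOt-Bu, THF, 0 °C) gives the C11=C12 vinyl compound F8. 9-BBN, then NaOH/H2O2, gives the C12 primary alcohol F9.
- I2, PPh3 and imidazole (Appel-type iodination) give the C12 iodide F10.
- Coupling with buta-1,3-dien-2-ylmagnesium chloride (from 2-chlorobuta-1,3-diene and Mg) under Li2CuCl4 catalysis in THF gives 28. Steps 16 to 19 are bypassed.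

**Further compounds**
F1 | step 11 | 5-hydroxy-3-methylene acid | OC(=O)CC(=C)C[C@@H](O)C1=C(C)CC[C@H]2OC(C)(C)OC[C@]12C
F2 | step 11 | 4-methylene delta-lactone | O=C1CC(=C)C[C@@H](O1)C2=C(C)CC[C@H]3OC(C)(C)OC[C@]23C
F3 | step 11 | dienyl silyl ketene acetal | C[Si](C)(C)OC1=CC(=C)C[C@@H](O1)C2=C(C)CC[C@H]3OC(C)(C)OC[C@]23C
F4 | step 11 | silyl ester of the 5,8(17)-dienoic acid | C[Si](C)(C)OC(=O)[C@@H]1[C@]2(C)CC[C@H]3OC(C)(C)OC[C@]3(C)C2=CCC1=C
F5 | step 11 | 5,8(17)-dienoic acid | OC(=O)[C@@H]1[C@]2(C)CC[C@H]3OC(C)(C)OC[C@]3(C)C2=CCC1=C
F6 | step 11 | 5,8(17)-dien-11-ol | OC[C@@H]1[C@]2(C)CC[C@H]3OC(C)(C)OC[C@]3(C)C2=CCC1=C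
F7 | step 11 | 8,17-spiro-epoxide (oxygen on the upper face) | OC[C@@H]1[C@]2(C)CC[C@H]3OC(C)(C)OC[C@]3(C)C2=CC[C@@]14CO4
F0 | step 13 | none | none
F8 | step 16 | C11=C12 vinyl compound | C=C[C@@H]1[C@]2(C)CC[C@H]3OC(C)(C)OC[C@]3(C)[C@H]2CC[C@]1(C)O[Si](CC)(CC)CC
F9 | step 16 | C12 primary alcohol | OCC[C@@H]1[C@]2(C)CC[C@H]3OC(C)(C)OC[C@]3(C)[C@H]2CC[C@]1(C)O[Si](CC)(CC)CC
F10 | step 16 | C12 iodide | ICC[C@@H]1[C@]2(C)CC[C@H]3OC(C)(C)OC[C@]3(C)[C@H]2CC[C@]1(C)O[Si](CC)(CC)CC
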